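The ring is traced back to a butadiene/2-bromoacrolein [4+2] cycloadduct: C5 of the cyclohexene carries a heteroatom and the chain carbon C1' and lies between the methylenes C4 and C6, the signature of an α-heterosubstituted acrolein adduct. One catalytic, enantioselective cycloaddition forms C5–C6 and C3–C4, closes the six-membered ring and fixes C5, with bromine holding the place of oxygen. The precursors are simply buta-1,3-diene and freshly made 2-bromoacrolein. Afterwards the bromide is exchanged for oxygen with inversion through a spiro-epoxide, the C2'–C16' alkynyl chain is attached at C1', and the C5 carbonate relays oxygen to C1 before the alkene is re-formed at C2=C3.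

Key step: step 4

Remarks
- Locants: ring atoms are C1 (secondary carbinol), C2=C3, C4, C5 (tertiary carbinol), C6; chain atoms are C1'–C16' counted from the ring. The target is the cis-diol (1S,3S)-1-[(12Z)-16-phenylhexadec-12-en-1-yl]cyclohex-4-ene-1,3-diol.
- Assumption on the chemistry: the (S)-configured oxazaborolidinium catalyst is taken, by analogy with its adducts of 2-bromoacrolein and cyclic dienes, to give the (R)-adduct 10; its antipode is equally accessible should the sense prove opposite.

Step 1
Reactants: 1 5-phenylpent-1-yne; 2 10-bromodecan-1-ol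
Product: 4 15-phenylpentadec-11-yn-1-ol, via lithium acetylide 3 (not isolated)
Conditions: 1 (2.3 equiv), n-BuLi (2.2 equiv), THF, −78 → 0 °C; DMPU, 2 (1 equiv), 0 °C → rt; H2O
Reagents that add atoms: none
Why: SN2 alkylation of a lithium acetylide at a primary bromide should be clean because the first equivalent of acetylide turns the hydroxyl into a lithium alkoxide that is a much poorer nucleophile than the acetylide in THF/DMPU, and no stereocentre is formed.

Step 2
Reactants: 4 15-phenylpentadec-11-yn-1-ol
Product: 5 (15-bromopentadec-4-yn-1-yl)benzene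
Conditions: CBr4, PPh3, CH2Cl2, 0 °C → rt
Reagents that add atoms: carbon tetrabromide, BrC(Br)(Br)Br
Why: Appel reaction, in which bromide displaces the alkoxyphosphonium group at the primary carbon under neutral conditions that leave the internal alkyne untouched.

Step 3
Reactants: 6 acrolein
Product: 8 2-bromoacrolein, via 2,3-dibromopropanal 7 (not isolated)
Conditions: Br2, CH2Cl2, −78 → 0 °C; then Et3N, 0 °C → rt; distilled and used fresh
Reagents that add atoms: bromine, BrBr
Why: Electrophilic addition of bromine to the enal followed by amine-induced dehydrobromination (loss of the acidic α-hydrogen and the β-bromide) is the standard preparation of this α-bromoenal.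

Step 4
Reactants: 8 2-bromoacrolein; 9 buta-1,3-diene
Product: 10 (1R)-1-bromocyclohex-3-ene-1-carbaldehyde
Conditions: (3aS)-3,3-diphenyl-1-(2-methylphenyl)tetrahydro-1H,3H-pyrrolo[1,2-c][1,3,2]oxazaborole (10 mol%), Tf2NH (10 mol%), 9 (5 equiv), CH2Cl2, −78 → −40 °C
Reagents that add atoms: none
Why: Coordination of the cationic boron Lewis acid to the formyl oxygen of 8 lowers the enal LUMO, and s-cis 9 then adds in a concerted, asynchronous [4+2] cycloaddition in which the bond to the β-carbon (C3–C4) is more advanced than the bond to the bromine-bearing carbon (C5–C6). The closest known reaction type is the chiral oxazaborolidine-catalysed Diels–Alder reaction of 2-bromoacrolein with simple acyclic and cyclic dienes. The cyclohexene ring closes by suprafacial–suprafacial union of the four-carbon diene unit (C6, C1, C2, C3) with the two-carbon dienophile unit (C5, C4), both σ-bonds arising in the one step. The new C5 stereocentre is controlled by the catalyst alone: the boron-bound aldehyde is held in one geometry and an aryl group of the catalyst screens one π-face, so that the diene is expected to attack the open face and give the (R)-bromide. The only selectivity needed is between the two enantiofaces of the dienophile, because the symmetrical, unsubstituted diene allows neither regioisomers nor endo/exo isomers, and it is secured by the single reactive conformation that the α-bromine and the two-point binding impose on the complexed enal.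

Step 5
Reactants: 10 (1R)-1-bromocyclohex-3-ene-1-carbaldehyde
Product: 12 (3S)-1-oxaspiro[2.5]oct-5-ene, via bromohydrin 11 (not isolated)
Conditions: NaBH4, MeOH, 0 °C; then 2 M aq NaOH, 0 °C → rt; pentane extraction, careful concentration
Reagents that add atoms: none
Why: Borohydride reduction of the aldehyde followed by base-induced halohydrin-to-epoxide closure, a 3-exo-tet intramolecular SN2 in which the alkoxide attacks C5 from the side opposite to bromide, so that the C5–O bond is made with inversion and the (S)-epoxide should result.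

Step 6
Reactants: 5 (15-bromopentadec-4-yn-1-yl)benzene; 12 (3S)-1-oxaspiro[2.5]oct-5-ene
Product: 14 (1S)-1-(16-phenylhexadec-12-yn-1-yl)cyclohex-3-en-1-ol, via Grignard reagent 13 (not isolated)
Conditions: 5, Mg, THF, 40 °C; then CuI (10 mol%), 12, THF, −30 → 0 °C; H2O
Reagents that add atoms: none
Why: Copper-catalysed opening of a 2,2-disubstituted epoxide by a primary alkyl Grignard reagent is an SN2 attack at the unhindered methylene C1', so the C5–O bond and its configuration are untouched and the remote internal alkyne is inert.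

Step 7
Reactants: 14 (1S)-1-(16-phenylhexadec-12-yn-1-yl)cyclohex-3-en-1-ol
Product: 15 tert-butyl (1S)-1-(16-phenylhexadec-12-yn-1-yl)cyclohex-3-en-1-yl carbonate
Conditions: n-BuLi, THF, −78 °C; Boc2O, −78 °C → rt; H2O
Reagents that add atoms: di-tert-butyl dicarbonate, CC(C)(C)OC(=O)OC(=O)OC(C)(C)C
Why: O-acylation of the pre-formed lithium tertiary alkoxide with Boc2O (carbonate formation) overcomes the hindrance that makes the neutral alcohol unreactive and does not touch the stereocentre.

Step 8
Reactants: 15 tert-butyl (1S)-1-(16-phenylhexadec-12-yn-1-yl)cyclohex-3-en-1-yl carbonate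
Product: 16 (1S,5S,6S)-6-iodo-1-(16-phenylhexadec-12-yn-1-yl)-2,4-dioxabicyclo[3.3.1]nonan-3-one
Conditions: NIS (1.5 equiv), MeCN, −20 → 0 °C, dark; aq Na2S2O3
Reagents that add atoms: N-iodosuccinimide, O=C1CCC(=O)N1I
Why: Iodocarbonate cyclisation of a homoallylic tert-butyl carbonate, in which reversible iodonium formation on C1=C2 is funnelled through the only productive path, attack of the axial carbonate carbonyl oxygen on C1 from its own face through a six-membered ring (C2 would need a seven-membered ring) and anti to iodine, so that C1–O is set cis to C5–O and C2–I trans to it while the tert-butyl group leaves as isobutene.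

Step 9
Reactants: 16 (1S,5S,6S)-6-iodo-1-(16-phenylhexadec-12-yn-1-yl)-2,4-dioxabicyclo[3.3.1]nonan-3-one
Product: 18 (1S,3S)-1-(16-phenylhexadec-12-yn-1-yl)cyclohex-4-ene-1,3-diol, via alkene carbonate 17 (not isolated)
Conditions: DBU (3 equiv), THF, 65 °C; then LiOH·H2O, H2O, rt
Reagents that add atoms: none
Why: E2 dehydroiodination is regiospecific because the axial C2–I bond of the rigid bicycle has an anti-periplanar hydrogen only at C3 (the C1 hydrogen is equatorial and at a bridgehead), and the following hydroxide hydrolysis of the cyclic carbonate cleaves only acyl C–O bonds, so both carbinol configurations are retained.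

Step 10
Reactants: 18 (1S,3S)-1-(16-phenylhexadec-12-yn-1-yl)cyclohex-4-ene-1,3-diol
Product: 19 (1S,3S)-1-[(12Z)-16-phenylhexadec-12-en-1-yl]cyclohex-4-ene-1,3-diol
Conditions: H2 (1 atm), Pd/CaCO3 poisoned with Pb(OAc)2, quinoline, EtOAc, rt, stopped after 1 equiv H2
Reagents that add atoms: none
Why: Lindlar semi-hydrogenation delivers both hydrogens to one face of the adsorbed alkyne and so gives the (Z)-alkene, while the poisoned catalyst leaves the disubstituted ring alkene, the allylic C–O bond and the arene untouched.

Compound list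
1 | 5-phenylpent-1-yne | C#CCCCc1ccccc1 | starting material
2 | 10-bromodecan-1-ol | OCCCCCCCCCCBr | starting material
3 | (5-phenylpent-1-yn-1-yl)lithium | [Li]C#CCCCc1ccccc1 | intermediate
4 | 15-phenylpentadec-11-yn-1-ol | OCCCCCCCCCCC#CCCCc1ccccc1 | intermediate
5 | (15-bromopentadec-4-yn-1-yl)benzene | BrCCCCCCCCCCC#CCCCc1ccccc1 | intermediate
6 | acrolein (prop-2-enal) | C=CC=O | starting material
7 | 2,3-dibromopropanal (racemic) | O=CC(Br)CBr | intermediate
8 | 2-bromoacrolein (2-bromoprop-2-enal) | C=C(Br)C=O | intermediate
9 | buta-1,3-diene | C=CC=C | starting material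
10 | (1R)-1-bromocyclohex-3-ene-1-carbaldehyde | C1=CCC[C@](Br)(C=O)C1 | intermediate
11 | [(1R)-1-bromocyclohex-3-en-1-yl]methanol | C1=CCC[C@](Br)(CO)C1 | intermediate
12 | (3S)-1-oxaspiro[2.5]oct-5-ene | C1=CCC[C@@]2(CO2)C1 | intermediate
13 | (15-phenylpentadec-11-yn-1-yl)magnesium bromide | Br[Mg]CCCCCCCCCCC#CCCCc1ccccc1 | intermediate
14 | (1S)-1-(16-phenylhexadec-12-yn-1-yl)cyclohex-3-en-1-ol | C1=CCC[C@@](O)(CCCCCCCCCCCC#CCCCc2ccccc2)C1 | intermediate
15 | tert-butyl (1S)-1-(16-phenylhexadec-12-yn-1-yl)cyclohex-3-en-1-yl carbonate | C1=CCC[C@@](OC(=O)OC(C)(C)C)(CCCCCCCCCCCC#CCCCc2ccccc2)C1 | intermediate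
16 | (1S,5S,6S)-6-iodo-1-(16-phenylhexadec-12-yn-1-yl)-2,4-dioxabicyclo[3.3.1]nonan-3-one | I[C@H]1CC[C@@]2(CCCCCCCCCCCC#CCCCc3ccccc3)C[C@@H]1OC(=O)O2 | intermediate
17 | (1S,5S)-1-(16-phenylhexadec-12-yn-1-yl)-2,4-dioxabicyclo[3.3.1]non-6-en-3-one | O=C1O[C@@H]2C=CC[C@@](O1)(CCCCCCCCCCCC#CCCCc3ccccc3)C2 | intermediate
18 | (1S,3S)-1-(16-phenylhexadec-12-yn-1-yl)cyclohex-4-ene-1,3-diol | O[C@@H]1C=CC[C@@](O)(CCCCCCCCCCCC#CCCCc2ccccc2)C1 | intermediate
19 | (1S,3S)-1-[(12Z)-16-phenylhexadec-12-en-1-yl]cyclohex-4-ene-1,3-diol | O[C@@H]1C=CC[C@@](O)(CCCCCCCCCCC/C=C\CCCc2ccccc2)C1 | target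

Total step count: 10
Longest linear sequence: 8 steps (steps 3–10, from acrolein 6)

Steps most likely to fail

Step 4. The cycloaddition may show poor enantioface discrimination or stall, because unsubstituted butadiene is a sluggish diene and the strong acid can polymerise the bromoenal. The fallback sets the stereocentre by Sharpless asymmetric epoxidation instead. Setting out from 9, a thermal Diels–Alder reaction with methyl propiolate gives methyl cyclohexa-1,4-diene-1-carboxylate F1, and i-Bu2AlH reduction gives (cyclohexa-1,4-dien-1-yl)methanol F2. Ti(OiPr)4, L-(+)-diethyl tartrate and t-BuOOH epoxidise only the allylic alkene and should give [(1S,6S)-7-oxabicyclo[4.1.0]hept-3-en-1-yl]methanol F3 (the D-(−)-tartrate is used if the facial sense proves opposite). LiAlH4 delivers hydride to the secondary epoxide carbon to give (1S)-1-(hydroxymethyl)cyclohex-3-en-1-ol F4. Selective tosylation of the primary hydroxyl gives [(1S)-1-hydroxycyclohex-3-en-1-yl]methyl 4-methylbenzenesulfonate F5, and NaH closes it to the spiro-epoxide, coming back to the route at 12.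

Step 8. The carbonate oxygen may fail to intercept the iodonium ion, through slow closure to the bridged bicycle, competing iodination of the alkyne or ionisation of the tertiary carbonate; incomplete Boc transfer in step 7 feeds the same problem. The fallback avoids the carbonate altogether. Setting out from 14, the free tertiary hydroxyl directs epoxidation with VO(acac)2 and t-BuOOH to its own face to give (1S,3S,6R)-3-(16-phenylhexadec-12-yn-1-yl)-7-oxabicyclo[4.1.0]heptan-3-ol F6. Sodium benzeneselenolate (PhSeSePh, NaBH4, EtOH) should open it trans-diaxially at C2, the chain staying equatorial, to give (1S,3S,4S)-1-(16-phenylhexadec-12-yn-1-yl)-4-(phenylselanyl)cyclohexane-1,3-diol F7. H2O2 then gives (1S,3S,4S)-4-(benzeneseleninyl)-1-(16-phenylhexadec-12-yn-1-yl)cyclohexane-1,3-diol F8, whose syn-elimination away from the carbinol carbon forms the C2=C3 alkene, coming back to the route at 18.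

Step 5. Dehydrobromination of the tertiary bromide may compete with ring closure, and the small epoxide may be lost on concentration. The fallback attaches the chain before the epoxide is made. Setting out from 10, addition of Grignard reagent 13 (THF, −78 °C) to the aldehyde gives 1-[(1R)-1-bromocyclohex-3-en-1-yl]-16-phenylhexadec-12-yn-1-ol F9 as a mixture of carbinol epimers. NaH in THF closes it with the same inversion at C5 to (3S)-2-(15-phenylpentadec-11-yn-1-yl)-1-oxaspiro[2.5]oct-5-ene F10, and LiEt3BH delivers hydride to the less substituted epoxide carbon C1', coming back to the route at 14 with 12 bypassed.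

Further compounds
F1 | step 4 | methyl cyclohexa-1,4-diene-1-carboxylate | COC(=O)C1=CCC=CC1
F2 | step 4 | (cyclohexa-1,4-dien-1-yl)methanol | OCC1=CCC=CC1
F3 | step 4 | [(1S,6S)-7-oxabicyclo[4.1.0]hept-3-en-1-yl]methanol | OC[C@@]12CC=CC[C@@H]1O2
F4 | step 4 | (1S)-1-(hydroxymethyl)cyclohex-3-en-1-ol | C1=CCC[C@@](O)(CO)C1
F5 | step 4 | [(1S)-1-hydroxycyclohex-3-en-1-yl]methyl 4-methylbenzenesulfonate | C1=CCC[C@@](O)(COS(=O)(=O)c2ccc(C)cc2)C1
F6 | step 8 | (1S,3S,6R)-3-(16-phenylhexadec-12-yn-1-yl)-7-oxabicyclo[4.1.0]heptan-3-ol | O[C@@]1(CCCCCCCCCCCC#CCCCc3ccccc3)CC[C@H]2O[C@H]2C1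
F7 | step 8 | (1S,3S,4S)-1-(16-phenylhexadec-12-yn-1-yl)-4-(phenylselanyl)cyclohexane-1,3-diol | c3ccccc3[Se][C@H]1CC[C@@](O)(CCCCCCCCCCCC#CCCCc2ccccc2)C[C@@H]1O
F8 | step 8 | (1S,3S,4S)-4-(benzeneseleninyl)-1-(16-phenylhexadec-12-yn-1-yl)cyclohexane-1,3-diol (mixture at selenium) | O=[Se](c3ccccc3)[C@H]1CC[C@@](O)(CCCCCCCCCCCC#CCCCc2ccccc2)C[C@@H]1O
F9 | step 5 | 1-[(1R)-1-bromocyclohex-3-en-1-yl]-16-phenylhexadec-12-yn-1-ol (both C1 epimers) | C1=CCC[C@](Br)(C(O)CCCCCCCCCCC#CCCCc2ccccc2)C1
F10 | step 5 | (3S)-2-(15-phenylpentadec-11-yn-1-yl)-1-oxaspiro[2.5]oct-5-ene (both C2 epimers) | C1=CCC[C@@]2(C(CCCCCCCCCCC#CCCCc3ccccc3)O2)C1
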